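The cyclopentane ring of the indane is the ring to cut. It consists only of ring A carbons C5 and C6 (chromene numbering), the cyclobutane bond Ca–Cb (Ca bonded to the benzylic CH2, Cb bonded to C5) and that one benzylic carbon. A palladium-catalysed (2+2+1) annulation of a ring A iodide, a cyclobutene and CO should form C5–Cb, Ca–C(O) and C(O)–C6 in one operation. It closes the ring as an indanone and sets Ca and Cb from the lone stereocentre Cc. The precursors are 5-iodo-7-methoxy-2,2-dimethylchromene and an enantiopure 3-aryl-4,4-dimethylcyclobutene whose aryl group is the bis-silylated catechol ring B.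

Key step: step 10

Labels: ring A is the benzene ring of the chromene (C4a, C5–C8, C8a) and ring B is the catechol ring. Ca is the cyclobutane CH next to the benzylic carbon, Cb the cyclobutane CH on C5, Cc the cyclobutane CH carrying ring B, and Cd the CMe2 carbon. Ce is the carbon between Ca and C6. TBS is tert-butyldimethylsilyl.

Assumption: the (2S,5S)-amine is taken to give the (R)-cyclobutanone. The model has the styrene meeting the keteniminium carbon with its ArCH end in the quadrant free of a pyrrolidine methyl group. The sense must be confirmed on the ketone, and the equally available (2R,5R)-amine would be used if it is reversed.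

Remark on the key-step partners:
- HI is released, so a base belongs to the reaction.
- An iodide is used so that oxidative addition under CO runs at a temperature the cyclobutene survives.
- An insoluble carbonate in an anhydrous, weakly polar solvent keeps the aryl silyl ethers on.

Step 1
Reactants: 1 3-bromo-5-methoxyphenol; 2 3-chloro-3-methylbut-1-yne
Product: 3 1-bromo-3-methoxy-5-[(2-methylbut-3-yn-2-yl)oxy]benzene
Conditions: DBU, CuCl2 (1 mol %), MeCN, 0 °C to rt
Reagents that add atoms: none
Why: Copper-catalysed O-alkylation of a phenol with a tertiary propargylic chloride is the standard way to aryl 1,1-dimethylpropargyl ethers, and neither the aryl bromide nor the methyl ether reacts at 0 °C.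

Step 2
Reactants: 3 1-bromo-3-methoxy-5-[(2-methylbut-3-yn-2-yl)oxy]benzene
Product: 5 5-bromo-7-methoxy-2,2-dimethyl-2H-chromene, via allenylphenol 4 (not isolated)
Conditions: PhNEt2, 185 °C
Reagents that add atoms: none
Why: Thermal aryl propargyl ether Claisen rearrangement gives 4, which passes on by 1,5-hydrogen shift and oxa-6π electrocyclisation to the chromene; migration should go mainly to the ortho carbon between oxygen and bromine, because a meta acceptor draws the migrating group towards itself and a meta donor sends it to its own para position, and both effects point to the same carbon here (a minor regioisomer, if formed, is removed by chromatography).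

Step 3
Reactants: 5 5-bromo-7-methoxy-2,2-dimethyl-2H-chromene
Product: 6 5-iodo-7-methoxy-2,2-dimethyl-2H-chromene
Conditions: CuI (5 mol %), trans-N,N'-dimethylcyclohexane-1,2-diamine (10 mol %), NaI, 1,4-dioxane, 110 °C
Reagents that add atoms: sodium iodide, [Na+].[I-]
Why: Copper-catalysed aromatic Finkelstein exchange, driven by the poor solubility of NaBr in dioxane, turns the bromide into the iodide that can undergo oxidative addition under CO at a temperature the cyclobutene partner tolerates.

Step 4
Reactants: 7 3,4-dihydroxybenzaldehyde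
Product: 8 3,4-bis(tert-butyldimethylsilyloxy)benzaldehyde
Conditions: TBSCl, imidazole, DMF, rt
Reagents that add atoms: tert-butyldimethylsilyl chloride, CC(C)(C)[Si](C)(C)Cl
Why: Imidazole-promoted silylation of both phenols; silyl ethers are kept for ring B because fluoride is the one release that spares the aryl methyl ether and the acid- and hydrogenation-sensitive chromene at the end.

Step 5
Reactants: 8 3,4-bis(tert-butyldimethylsilyloxy)benzaldehyde
Product: 9 3,4-bis(tert-butyldimethylsilyloxy)styrene
Conditions: MePPh3Br, n-BuLi, THF, 0 °C to rt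
Reagents that add atoms: methyltriphenylphosphonium bromide, C[P+](c1ccccc1)(c1ccccc1)c1ccccc1.[Br-]
Why: Wittig methylenation of a non-enolisable aromatic aldehyde, run without excess base so that the aryl silyl ethers stay on.

Step 6
Reactants: 10 isobutyryl chloride; 11 (2S,5S)-2,5-dimethylpyrrolidine
Product: 12 1-[(2S,5S)-2,5-dimethylpyrrolidin-1-yl]-2-methylpropan-1-one
Conditions: Et3N, CH2Cl2, 0 °C
Reagents that add atoms: none
Why: Simple N-acylation of a secondary amine with an acid chloride, which leaves the two stereocentres of the auxiliary untouched.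

Step 7
Reactants: 12 1-[(2S,5S)-2,5-dimethylpyrrolidin-1-yl]-2-methylpropan-1-one; 9 3,4-bis(tert-butyldimethylsilyloxy)styrene
Product: 15 (R)-3-[3,4-bis(tert-butyldimethylsilyloxy)phenyl]-2,2-dimethylcyclobutanone, via keteniminium triflate 13 (not isolated), via cyclobutaniminium triflate 14 (not isolated)
Conditions: Tf2O, 2,6-di-tert-butyl-4-methylpyridine, CH2Cl2, −20 °C to rt; then 9, 40 °C; then aq NaHCO3, 40 °C
Reagents that add atoms: water, O; triflic anhydride (counter-ion of 13 and 14 only), O=S(=O)(OS(=O)(=O)C(F)(F)F)C(F)(F)F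
Why: Keteniminium–alkene (2+2) cycloaddition under auxiliary control: amide activation gives 13 before the acid-sensitive styrene is added, the nucleophilic CH2 terminus of 9 bonds to the iminium carbon and the benzylic carbon then closes onto CMe2 (hence the 3-aryl-2,2-dimethyl pattern), the C2-symmetric pyrrolidine leaves one quadrant open for the ArCH end and so should set Cc, and mild hydrolysis of 14 frees the ketone and returns the amine.

Step 8
Reactants: 15 (R)-3-[3,4-bis(tert-butyldimethylsilyloxy)phenyl]-2,2-dimethylcyclobutanone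
Product: 17 (R)-3-[3,4-bis(tert-butyldimethylsilyloxy)phenyl]-4,4-dimethylcyclobut-1-enyl trifluoromethanesulfonate, via potassium enolate 16 (not isolated)
Conditions: KN(SiMe3)2, THF, −78 °C; then N-(5-chloro-2-pyridyl)bis(trifluoromethanesulfonimide), −78 °C
Reagents that add atoms: N-(5-chloro-2-pyridyl)bis(trifluoromethanesulfonimide), O=S(=O)(N(c1ccc(Cl)cn1)S(=O)(=O)C(F)(F)F)C(F)(F)F; potassium bis(trimethylsilyl)amide (potassium of 16 only), C[Si](C)(C)[N-][Si](C)(C)C.[K+]
Why: Only the CH2 group can be deprotonated because the other α-carbon is quaternary, so enolate 16 is a single regioisomer and its O-sulfonylation gives the enol triflate, while the non-acidic Cc–H is not touched.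

Step 9
Reactants: 17 (R)-3-[3,4-bis(tert-butyldimethylsilyloxy)phenyl]-4,4-dimethylcyclobut-1-enyl trifluoromethanesulfonate
Product: 18 (S)-4-(2,2-dimethylcyclobut-3-enyl)-1,2-bis(tert-butyldimethylsilyloxy)benzene
Conditions: Pd(OAc)2 (5 mol %), PPh3 (10 mol %), HCO2H, Et3N, DMF, 40 °C
Reagents that add atoms: none
Why: Palladium-catalysed hydrogenolysis of an enol triflate with formate (oxidative addition, formate exchange, loss of CO2, C–H reductive elimination) replaces OTf by H under conditions mild enough to avoid electrocyclic opening of the cyclobutene and leaves Cc as it is (the descriptor changes from R to S only because the priorities change).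

Step 10
Reactants: 6 5-iodo-7-methoxy-2,2-dimethyl-2H-chromene; 18 (S)-4-(2,2-dimethylcyclobut-3-enyl)-1,2-bis(tert-butyldimethylsilyloxy)benzene; 19 carbon monoxide
Product: 20 cyclobuta-fused indanone: C5 of ring A bonded to Cb, C6 bonded to the ketone carbon Ce, Ce bonded to Ca; Ca–H and Cb–H cis, 3,4-bis(TBSO)phenyl on Cc trans to ring A, Cd = CMe2 (Ca S, Cb S, Cc S)
Conditions: Pd(OAc)2 (10 mol %), PPh3 (25 mol %), K2CO3, PivOH (30 mol %), CO (1 atm), anhydrous anisole, 70 °C; 6 in slight excess
Reagents that add atoms: carbon monoxide (compound 19), [C-]#[O+]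
Why: Proposed new method: zerovalent palladium, formed from Pd(OAc)2, PPh3 and CO, should insert into the C5–I bond of 6, the aryl–palladium bond should add syn across the strained alkene of 18 (C5 to Cb, palladium to Ca), the resulting alkylpalladium has no syn β-hydrogen (Cd is quaternary, Cb–H points away) and so should take up CO with retention at Ca, and pivalate-assisted cleavage of C6–H followed by C–C reductive elimination should release 20 while K2CO3 absorbs HI. The closest known reaction types are aryl halide/norbornene/CO cascades to fused indanones, cyclocarbonylation of 2-halobiaryls to fluorenones and carbonylative indenone annulation of aryl halides with alkynes; a monocyclic cyclobutene has not been shown as the two-carbon partner. The one new ring, the cyclopentanone (C5, C6, Ce, Ca, Cb), closes through a six-membered acyl palladacycle by intramolecular C–H acylation at C6, the only open ortho site because C4a is substituted. Cb and Ca are set under substrate control: ring B on Cc shields one face, so aryl and palladium arrive on the other, and syn addition makes the ring fusion cis and trans to ring B. Three selectivities are needed: aryl to Cb rather than Ca, secured because on the reacting face Cb is flanked only by Cc–H whereas Ca is flanked by a methyl group of Cd and the short forming C–C bond is the more sensitive to crowding; alkene insertion before CO insertion, favoured by ring strain, a concentrated cyclobutene, only 1 atm of CO and the reversibility of aroylpalladium formation when no good nucleophile is present; and reaction at the cyclobutene rather than at the unstrained chromene alkene, which is shielded by its own CMe2 group. The temperature is capped at 70 °C to stay below conrotatory opening of 18, and the insoluble carbonate in anisole keeps the aryl silyl ethers intact.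

Step 11
Reactants: 20 cyclobuta-fused indanone
Product: 21 cyclobuta-fused indanol, OH on Ce syn to the cyclobutane (Ce R, Ca S, Cb S, Cc S)
Conditions: NaBH4, MeOH/THF, 0 °C to rt; basic work-up
Reagents that add atoms: none
Why: Borohydride 1,2-reduction of the aryl ketone, with hydride expected on the convex face of the cis-fused bicycle (away from Cd), so that OH on Ce is syn to the cyclobutane, a centre that is erased in the next step.

Step 12
Reactants: 21 cyclobuta-fused indanol
Product: 22 bis-TBS ether of the target (Ce = CH2; Ca S, Cb R, Cc S)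
Conditions: Et3SiH, CF3CO2H (few equiv), CH2Cl2, −78 to −40 °C; cold quench with Et3N
Reagents that add atoms: none
Why: Ionic hydrogenation: the alcohol ionises at low temperature to a cation at Ce that is stabilised by the ortho methoxy group and the para pyran oxygen, too stabilised to trigger cyclobutane ring expansion, and is trapped by Et3SiH before the slower C-protonation of the chromene alkene can compete, provided that acid and time are limited.

Step 13
Reactants: 22 bis-TBS ether of the target
Product: 23 target CNP0207533.1 (Ca S, Cb R, Cc S)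
Conditions: Bu4NF, AcOH, THF, 0 °C, argon
Reagents that add atoms: none
Why: Fluoride cleavage of the two aryl silyl ethers, buffered with acetic acid and run under argon so that no catecholate is exposed to oxidation, touches none of the three stereocentres and gives the target.

Compound list

1 | 3-bromo-5-methoxyphenol | COc1cc(O)cc(Br)c1 | starting material
2 | 3-chloro-3-methylbut-1-yne | C#CC(C)(C)Cl | starting material
3 | 1-bromo-3-methoxy-5-[(2-methylbut-3-yn-2-yl)oxy]benzene | COc1cc(Br)cc(OC(C)(C)C#C)c1 | intermediate
4 | 3-bromo-5-methoxy-2-(3-methylbuta-1,2-dienyl)phenol (allenylphenol, not isolated) | COc1cc(O)c(C=C=C(C)C)c(Br)c1 | intermediate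
5 | 5-bromo-7-methoxy-2,2-dimethyl-2H-chromene | COc1cc2c(c(Br)c1)C=CC(C)(C)O2 | intermediate
6 | 5-iodo-7-methoxy-2,2-dimethyl-2H-chromene | COc1cc2c(c(I)c1)C=CC(C)(C)O2 | intermediate
7 | 3,4-dihydroxybenzaldehyde | O=Cc1ccc(O)c(O)c1 | starting material
8 | 3,4-bis(tert-butyldimethylsilyloxy)benzaldehyde | O=Cc1ccc(O[Si](C)(C)C(C)(C)C)c(O[Si](C)(C)C(C)(C)C)c1 | intermediate
9 | 3,4-bis(tert-butyldimethylsilyloxy)styrene | C=Cc1ccc(O[Si](C)(C)C(C)(C)C)c(O[Si](C)(C)C(C)(C)C)c1 | intermediate
10 | isobutyryl chloride | CC(C)C(Cl)=O | starting material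
11 | (2S,5S)-2,5-dimethylpyrrolidine | C[C@H]1CC[C@H](C)N1 | starting material
12 | 1-[(2S,5S)-2,5-dimethylpyrrolidin-1-yl]-2-methylpropan-1-one | CC(C)C(=O)N1[C@@H](C)CC[C@@H]1C | intermediate
13 | (2S,5S)-2,5-dimethyl-1-(2-methylprop-1-enylidene)pyrrolidinium triflate (keteniminium triflate, not isolated) | CC(C)=C=[N+]1[C@@H](C)CC[C@@H]1C.[O-]S(=O)(=O)C(F)(F)F | intermediate
14 | cyclobutaniminium triflate of 15 with the (2S,5S)-auxiliary (not isolated) | CC1(C)C(=[N+]2[C@@H](C)CC[C@@H]2C)C[C@@H]1c1ccc(O[Si](C)(C)C(C)(C)C)c(O[Si](C)(C)C(C)(C)C)c1.[O-]S(=O)(=O)C(F)(F)F | intermediate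
15 | (R)-3-[3,4-bis(tert-butyldimethylsilyloxy)phenyl]-2,2-dimethylcyclobutanone | CC1(C)C(=O)C[C@@H]1c1ccc(O[Si](C)(C)C(C)(C)C)c(O[Si](C)(C)C(C)(C)C)c1 | intermediate
16 | potassium enolate of 15 (not isolated) | CC1(C)C([O-])=C[C@@H]1c1ccc(O[Si](C)(C)C(C)(C)C)c(O[Si](C)(C)C(C)(C)C)c1.[K+] | intermediate
17 | (R)-3-[3,4-bis(tert-butyldimethylsilyloxy)phenyl]-4,4-dimethylcyclobut-1-enyl trifluoromethanesulfonate | CC1(C)C(OS(=O)(=O)C(F)(F)F)=C[C@@H]1c1ccc(O[Si](C)(C)C(C)(C)C)c(O[Si](C)(C)C(C)(C)C)c1 | intermediate
18 | (S)-4-(2,2-dimethylcyclobut-3-enyl)-1,2-bis(tert-butyldimethylsilyloxy)benzene | CC1(C)C=C[C@@H]1c1ccc(O[Si](C)(C)C(C)(C)C)c(O[Si](C)(C)C(C)(C)C)c1 | intermediate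
19 | carbon monoxide | [C-]#[O+] | starting material
20 | cyclobuta-fused indanone, silylated ring B (Ca S, Cb S, Cc S) | COc1cc2c(c3c1C(=O)[C@H]1[C@@H]3[C@H](c3ccc(O[Si](C)(C)C(C)(C)C)c(O[Si](C)(C)C(C)(C)C)c3)C1(C)C)C=CC(C)(C)O2 | intermediate
21 | cyclobuta-fused indanol, OH syn to the cyclobutane (Ce R, Ca S, Cb S, Cc S) | COc1cc2c(c3c1[C@H](O)[C@H]1[C@@H]3[C@H](c3ccc(O[Si](C)(C)C(C)(C)C)c(O[Si](C)(C)C(C)(C)C)c3)C1(C)C)C=CC(C)(C)O2 | intermediate
22 | bis-TBS ether of the target (Ca S, Cb R, Cc S) | COc1cc2c(c3c1C[C@H]1[C@@H]3[C@H](c3ccc(O[Si](C)(C)C(C)(C)C)c(O[Si](C)(C)C(C)(C)C)c3)C1(C)C)C=CC(C)(C)O2 | intermediate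
23 | CNP0207533.1 (Ca S, Cb R, Cc S) | COc1cc2c(c3c1C[C@H]1[C@@H]3[C@H](c3ccc(O)c(O)c3)C1(C)C)C=CC(C)(C)O2 | target

Total step count: 13. Longest linear sequence: 9 steps (7 → 8 → 9 → 15 → 17 → 18 → 20 → 21 → 22 → 23).

Steps most likely to fail

1. Step 10. Several processes could derail it:
   - CO insertion ahead of alkene insertion, which would transpose the carbonyl to C5.
   - Carbopalladation in the reverse orientation, followed by β-hydride loss at Cc.
   - Stalling at the acylpalladium stage.
   - Thermal ring opening of the cyclobutene.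

   Fallback, from 17 and 6 back to 20, makes the three bonds one at a time by known reactions. Palladium-catalysed methoxycarbonylation of 17 (Pd(OAc)2, PPh3, CO, MeOH, Et3N, DMF, rt) should give methyl (R)-3-[3,4-bis(TBSO)phenyl]-4,4-dimethylcyclobut-1-ene-1-carboxylate F1. Iodine–magnesium exchange on 6 with iPrMgCl·LiCl should give (7-methoxy-2,2-dimethyl-2H-chromen-5-yl)magnesium chloride F2. Under CuBr·SMe2 catalysis this should add 1,4 to F1 at Cb, anti to ring B. A cold acetic acid quench should then protonate the enolate at Ca on the face away from ring A to give the cis ester F3. Me3SnOH in 1,2-dichloroethane should cleave the methyl ester without touching the silyl ethers or Ca, giving the carboxylic acid F4. 1-Chloro-N,N,2-trimethylpropenylamine should convert it under neutral conditions into the acid chloride F5. SnCl4 at −78 °C should close the ring by intramolecular Friedel–Crafts acylation at the doubly activated C6 to give 20.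

2. Step 7. The remote auxiliary may discriminate the faces weakly or in the wrong sense, and the electron-rich styrene may oligomerise cationically.

   Fallback, from 9 back to 15, replaces auxiliary control by reagent control. N,N-dimethylisobutyramide, Tf2O and collidine should give tetramethylketeniminium triflate F6. This adds to 9 to give the racemic cyclobutaniminium triflate F7, and hydrolysis gives the racemic ketone F8. Corey–Bakshi–Shibata reduction follows, with BH3·SMe2 and (S)-1-methyl-3,3-diphenyltetrahydro-1H,3H-pyrrolo[1,2-c][1,3,2]oxazaborole. It should fix the carbinol carbon as R in both antipodes, so the (R)-ketone becomes the cis-(1R,3R)-cyclobutanol F9 and the (S)-ketone becomes the trans-(1R,3S)-cyclobutanol F10. The diastereomers are separated on silica, and Dess–Martin oxidation of F9 returns enantiopure 15.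

3. Step 12. The chromene alkene may be protonated and then captured by hydride or dimerise, and the cation at Ce may lose a proton.

   Fallback, from 20 back to 22, avoids acid and cations altogether. Condensation of 20 with TsNHNH2 (EtOH, catalytic pyridinium p-toluenesulfonate, 60 °C) should give the tosylhydrazone F11. Catecholborane in CHCl3 at −10 °C reduces the C=N bond. Warming with NaOAc·3H2O then expels sulfinate and nitrogen to leave CH2 at Ce, giving 22 with the cis ring fusion unchanged.

Further compounds

F1 | step 10 | methyl (R)-3-[3,4-bis(TBSO)phenyl]-4,4-dimethylcyclobut-1-ene-1-carboxylate | CC1(C)C(C(=O)OC)=C[C@@H]1c1ccc(O[Si](C)(C)C(C)(C)C)c(O[Si](C)(C)C(C)(C)C)c1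
F2 | step 10 | (7-methoxy-2,2-dimethyl-2H-chromen-5-yl)magnesium chloride | COc1cc2c(c([Mg]Cl)c1)C=CC(C)(C)O2
F3 | step 10 | methyl cyclobutanecarboxylate with ester on Ca cis to ring A on Cb and ring B on Cc trans to both | COc1cc2c(c(c1)[C@H]1[C@H](c3ccc(O[Si](C)(C)C(C)(C)C)c(O[Si](C)(C)C(C)(C)C)c3)C(C)(C)[C@H]1C(=O)OC)C=CC(C)(C)O2
F4 | step 10 | carboxylic acid from F3 | COc1cc2c(c(c1)[C@H]1[C@H](c3ccc(O[Si](C)(C)C(C)(C)C)c(O[Si](C)(C)C(C)(C)C)c3)C(C)(C)[C@H]1C(=O)O)C=CC(C)(C)O2
F5 | step 10 | acid chloride from F4 | COc1cc2c(c(c1)[C@H]1[C@H](c3ccc(O[Si](C)(C)C(C)(C)C)c(O[Si](C)(C)C(C)(C)C)c3)C(C)(C)[C@H]1C(=O)Cl)C=CC(C)(C)O2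
F6 | step 7 | tetramethylketeniminium triflate | CC(C)=C=[N+](C)C.[O-]S(=O)(=O)C(F)(F)F
F7 | step 7 | racemic N,N-dimethylcyclobutaniminium triflate | CC1(C)C(=[N+](C)C)CC1c1ccc(O[Si](C)(C)C(C)(C)C)c(O[Si](C)(C)C(C)(C)C)c1.[O-]S(=O)(=O)C(F)(F)F
F8 | step 7 | racemic 3-[3,4-bis(TBSO)phenyl]-2,2-dimethylcyclobutanone | CC1(C)C(=O)CC1c1ccc(O[Si](C)(C)C(C)(C)C)c(O[Si](C)(C)C(C)(C)C)c1
F9 | step 7 | cis-(1R,3R)-3-[3,4-bis(TBSO)phenyl]-2,2-dimethylcyclobutanol | CC1(C)[C@H](O)C[C@@H]1c1ccc(O[Si](C)(C)C(C)(C)C)c(O[Si](C)(C)C(C)(C)C)c1
F10 | step 7 | trans-(1R,3S)-3-[3,4-bis(TBSO)phenyl]-2,2-dimethylcyclobutanol | CC1(C)[C@H](O)C[C@H]1c1ccc(O[Si](C)(C)C(C)(C)C)c(O[Si](C)(C)C(C)(C)C)c1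
F11 | step 12 | tosylhydrazone of 20 (C=N geometry not defined) | COc1cc2c(c3c1C(=NNS(=O)(=O)c4ccc(C)cc4)[C@H]1[C@@H]3[C@H](c3ccc(O[Si](C)(C)C(C)(C)C)c(O[Si](C)(C)C(C)(C)C)c3)C1(C)C)C=CC(C)(C)O2
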